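**Retrosynthetic overview**
1. Cyclobutane (last ring). The target is an isomer of its own prenyl ester. C–O heterolysis passes a dimethylallyl cation from the carboxylate (a diphosphate surrogate) to one of two geminal prenyl groups. The lavandulyl-type cation closes 4-exo and loses H+, which sets C6, C1' and C3'.
2. Chromanone ring. Alkaloid-catalysed oxa-Michael closure of the tigloyl chain on the dearomatised core sets C2 and C3.
3. Dearomatised ring A. One-pot lactone opening by prenoxide and geminal C-prenylation of the only free ring carbon.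
4. First ring. The 4-phenyldihydrocoumarin ring is made by carbene-catalysed cinnamoyl transfer and annulation onto tigloylphloroglucinol (sets the benzylic centre). It is opened again later.
5. Order: Friedel–Crafts acylation → lactone ring (made, then opened) → dearomatised ring A → chromanone ring → cyclobutane. Each ring closure copies a presumed biosynthetic event.

Assumption: CIP descriptors refer to the enol tautomers as drawn, and the sense of induction of the triazolium carbene and of quinine is taken by analogy with their established substrate classes (the antipodal salt and quinidine are equally available).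

Prenyl = 3-methylbut-2-enyl. Tigloyl = (E)-2-methylbut-2-enoyl.

**Step 1**
Reactants: 1 phloroglucinol; 2 tigloyl chloride
Product: 3 tigloylphloroglucinol [(E)-2-methyl-1-(2,4,6-trihydroxyphenyl)but-2-en-1-one]
Conditions: AlCl3 (3.5 equiv), CH2Cl2/MeNO2, 0 °C to rt; ice/1 M HCl
Reagents that add atoms: tigloyl chloride (2), C/C=C(\C)C(=O)Cl
Why: Friedel–Crafts C-acylation of the symmetric, threefold-activated arene stops after one acyl group because the chelated aryl ketone is deactivated, the tigloyl enone stays open with E geometry at or below room temperature, and no stereocentre is formed.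

**Step 2**
Reactants: 3 tigloylphloroglucinol; 4 (Z)-α-bromocinnamaldehyde
Product: 5 (4S)-5,7-dihydroxy-6-[(E)-2-methylbut-2-enoyl]-4-phenylchroman-2-one
Conditions: (5aS,10bR)-2-mesityl-5a,10b-dihydro-4H,6H-indeno[2,1-b][1,2,4]triazolo[4,3-d][1,4]oxazin-2-ium tetrafluoroborate (10 mol %), Na2CO3 (1.1 equiv), 4 Å MS, toluene/THF, rt
Reagents that add atoms: (Z)-α-bromocinnamaldehyde (4), O=C/C(Br)=C/c1ccccc1
Why: Carbene-catalysed [3+3] annulation, in which the Breslow intermediate of 4 expels bromide to give the cinnamoyl azolium (a cinnamoyl-thioester equivalent), one of the two equivalent free ring carbons of 3 adds in Michael fashion to the face left open by the aminoindanol backbone (benzylic centre S), and lactonisation on the non-chelated para-oxygen releases the catalyst (a lactone on an ortho-oxygen would converge to the same ester in step 3).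

**Step 3**
Reactants: 5 the lactone; 6 prenol; 7 prenyl bromide
Product: 10 prenyl (3S)-3-{2,4-dihydroxy-3,3-bis(3-methylbut-2-enyl)-5-[(E)-2-methylbut-2-enoyl]-6-oxocyclohexa-1,4-dien-1-yl}-3-phenylpropanoate, via aromatic prenyl ester 8 (not isolated), via mono-C-prenyl arene 9 (not isolated)
Conditions: 6 (1.1 equiv), LiHMDS (4.1 equiv, in portions), THF/toluene, −78 to 0 °C; 7 (2.1 equiv), 0 °C; aq. NH4Cl
Reagents that add atoms: prenol (6), CC(C)=CCO; prenyl bromide (7), CC(C)=CCBr
Why: Lithium prenoxide transesterifies the aryl lactone irreversibly (a phenoxide is released) and a lupulone-type alkylative dearomatisation follows, the lithium polyphenoxide being C-alkylated at its only free ring carbon and, after re-aromatising deprotonation, again at this least hindered carbon; the two new groups are identical, so no stereocentre arises, and the benzylic centre is not touched.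

**Step 4**
Reactants: 10 the open-chain tigloyl trione ester
Product: 12 prenyl (3S)-3-[(2R,3R)-5-hydroxy-2,3-dimethyl-6,6-bis(3-methylbut-2-enyl)-4,7-dioxo-3,4,6,7-tetrahydro-2H-chromen-8-yl]-3-phenylpropanoate, via cis-chromanone 11 (not isolated)
Conditions: (−)-quinine (20 mol %), PhCl, 10 °C; then MgI2 (1.5 equiv), Et2O/PhCl, rt
Reagents that add atoms: none
Why: Cinchona-alkaloid-catalysed intramolecular oxa-Michael addition, in which quinine deprotonates only the vinylogous acid so that charge sits on the oxygen para to the quaternary carbon, the other flanking enol OH stays chelated to the tigloyl C=O and holds the alkene over that oxygen (regiochemistry), the quinuclidinium/C9-OH ion pair selects the alkene face (C2 = R), kinetic protonation gives the cis product, and MgI2-promoted enolisation epimerises C3 to the diequatorial trans isomer (C3 = R) without retro-Michael opening.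

**Step 5**
Reactants: 12 the gem-diprenyl chromanone prenyl ester
Product: 13 target, (3S)-3-[(2R,3R,6R)-6-{[(1R,3S)-2,2-dimethyl-3-(prop-1-en-2-yl)cyclobutyl]methyl}-5-hydroxy-2,3-dimethyl-6-(3-methylbut-2-enyl)-4,7-dioxo-3,4,6,7-tetrahydro-2H-chromen-8-yl]-3-phenylpropanoic acid
Conditions: MeAlCl2 (3.5 equiv), CH2Cl2 (0.005 M), −78 to −30 °C; cold 1 M HCl
Reagents that add atoms: none
Why: Proposed new method: MeAlCl2 turns the chelated enol into its aluminium chelate (methane) and complexes the C7 carbonyl, so no oxygen nucleophile or proton source remains, then ionises the prenyl ester to a contact ion pair of the dimethylallyl cation and the substrate's own aluminium carboxylate (diphosphate surrogate and chiral leaving group); the small benzylic H must face the bulky Al-bound C7=O, which puts the CH2CO2Al arm on one ring face and phenyl on the other, so the cation reaches only the syn prenyl group (C6 = R), that prenyl reacts in its extended A(1,3)-minimised conformer on the alkene face open towards C7 and anti to the ring (C1' = R), the tertiary lavandulyl-type cation closes 4-exo reversibly on the new trisubstituted alkene to the cis-1,3-diequatorial cyclobutane (C3' = S), and carboxylate/Al–Me removes a methyl proton irreversibly to give the isopropenyl group; the closest known reaction types are the Gassman cationic [2+2] cycloaddition of allyl cations with unactivated trisubstituted alkenes, organoaluminium-promoted heterolysis of allylic esters and phosphates in biogenetic-type terpene cyclisations with chiral leaving groups, and Lewis-acid cleavage of prenyl esters.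

**Compound list**
1 | phloroglucinol | Oc1cc(O)cc(O)c1 | starting material
2 | tigloyl chloride | C/C=C(\C)C(=O)Cl | starting material
3 | tigloylphloroglucinol | C/C=C(\C)C(=O)c1c(O)cc(O)cc1O | intermediate
4 | (Z)-α-bromocinnamaldehyde | O=C/C(Br)=C/c1ccccc1 | starting material
5 | (4S)-5,7-dihydroxy-6-tigloyl-4-phenylchroman-2-one | O=C1C[C@@H](c2ccccc2)c3c(O1)cc(O)c(C(=O)/C(C)=C/C)c3O | intermediate
6 | prenol | CC(C)=CCO | starting material
7 | prenyl bromide | CC(C)=CCBr | starting material
8 | prenyl (3S)-3-phenyl-3-(2,4,6-trihydroxy-3-tigloylphenyl)propanoate | C/C=C(\C)C(=O)c1c(O)cc(O)c([C@@H](CC(=O)OCC=C(C)C)c2ccccc2)c1O | intermediate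
9 | prenyl (3S)-3-phenyl-3-(2,4,6-trihydroxy-3-prenyl-5-tigloylphenyl)propanoate | C/C=C(\C)C(=O)c1c(O)c(CC=C(C)C)c(O)c([C@@H](CC(=O)OCC=C(C)C)c2ccccc2)c1O | intermediate
10 | prenyl (3S)-3-(2,4-dihydroxy-6-oxo-3,3-diprenyl-5-tigloylcyclohexa-1,4-dien-1-yl)-3-phenylpropanoate | CC(C)=CCC1(CC=C(C)C)C(O)=C([C@@H](CC(=O)OCC=C(C)C)c2ccccc2)C(=O)C(C(=O)/C(C)=C/C)=C1O | intermediate
11 | (2R,3S)-cis-chromanone prenyl ester, benzylic S | CC(C)=CCC1(CC=C(C)C)C(=O)C([C@@H](CC(=O)OCC=C(C)C)c2ccccc2)=C2O[C@H](C)[C@H](C)C(=O)C2=C1O | intermediate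
12 | (2R,3R)-trans-chromanone prenyl ester, benzylic S | CC(C)=CCC1(CC=C(C)C)C(=O)C([C@@H](CC(=O)OCC=C(C)C)c2ccccc2)=C2O[C@H](C)[C@@H](C)C(=O)C2=C1O | intermediate
13 | CNP0103716.3 | C=C(C)[C@@H]1C[C@H](C[C@@]2(CC=C(C)C)C(=O)C([C@@H](CC(=O)O)c3ccccc3)=C3O[C@H](C)[C@@H](C)C(=O)C3=C2O)C1(C)C | target

**Total step count:** 5. **Longest linear sequence:** 5 (from phloroglucinol).

**Steps most likely to fail**

Most at risk is step 5.
- The tertiary cation may be caught by a ring oxygen to give a pyran.
- It may lose a proton to give the open lavandulyl diene.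
- It may pick up chloride.
- After closure it may ring-expand to a cyclopentyl cation.
- The three new centres depend on an ion-pair model that has not been tested.

The fallback gives up the cationic closure and takes the cyclobutane from the chiral pool. It sets out from 5 and comes back to the route at 13. (1S,5S)-(−)-verbenone F1 is cleaved with RuCl3 (cat.)/NaIO4 to (1S,3R)-cis-pinononic acid F2. This is methylenated with Ph3P=CH2 to the isopropenyl acid F3, reduced with LiAlH4 to the cyclobutylmethanol F4, and converted with I2, PPh3 and imidazole into the cyclobutylmethyl iodide F5. Lactone 5 is opened with lithium allyloxide to the aromatic allyl ester F6, which is C-alkylated in the same flask with F5 to the cyclobutylmethyl arene F7. LiHMDS and 7 then dearomatise it to the open-chain trione allyl ester F8, and the epimer at the new quaternary carbon is removed by chromatography. Quinine and then MgI2 close it through the cis-chromanone allyl ester F9 to the trans-chromanone allyl ester F10. Pd(PPh3)4 with morpholine frees the acid 13.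

Second is step 4. The vinylogous-acid oxygen is a weaker nucleophile than a phenol, a reversible closure would erode C2, and closure on the other flanking oxygen cannot be excluded. The fallback closes the ring before dearomatisation, on the o-tigloylphenol itself, which is the substrate class for which the alkaloid-catalysed closure is established. It sets out from 3 and comes back at 12. Quinine gives the cis-dihydroxychromanone F11 and MgI2 the trans-dihydroxychromanone F12. Annulation with 4 under the conditions of step 2 gives the tricyclic lactone F13; the issue then shifts to C8 versus C6 attack, which may need a separation. Lithium prenoxide followed by portionwise LiHMDS and 7, as in step 3, leads through the aromatic chromanone ester F14 and the 6-prenyl chromanone ester F15 to 12.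

Third is step 2. The acidic polyphenol may keep the carbene protonated, simple O-cinnamoylation or a second annulation may compete, and the enantioselectivity on this nucleophile is unknown. The fallback switches from acyl-azolium to iminium activation. It sets out from 3 and comes back at 5. Cinnamaldehyde and α,α-diphenylprolinol trimethylsilyl ether (20 mol %, the enantiomer giving 4S) effect a Friedel–Crafts alkylation and hemiacetalisation to the 4-phenylchroman-2-ol lactol F16. Ag2CO3 on Celite in toluene then oxidises it to lactone 5.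

**Further compounds**
F1 | step 5 | (1S,5S)-(−)-verbenone (purchased) | O=C1C=C(C)[C@@H]2C[C@H]1C2(C)C
F2 | step 5 | (1S,3R)-3-acetyl-2,2-dimethylcyclobutane-1-carboxylic acid | CC(=O)[C@@H]1C[C@H](C(=O)O)C1(C)C
F3 | step 5 | (1S,3S)-2,2-dimethyl-3-(prop-1-en-2-yl)cyclobutane-1-carboxylic acid | C=C(C)[C@@H]1C[C@H](C(=O)O)C1(C)C
F4 | step 5 | [(1S,3S)-2,2-dimethyl-3-(prop-1-en-2-yl)cyclobutyl]methanol | C=C(C)[C@@H]1C[C@H](CO)C1(C)C
F5 | step 5 | (1S,3S)-1-(iodomethyl)-2,2-dimethyl-3-(prop-1-en-2-yl)cyclobutane | C=C(C)[C@@H]1C[C@H](CI)C1(C)C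
F6 | step 5 | allyl (3S)-3-phenyl-3-(2,4,6-trihydroxy-3-tigloylphenyl)propanoate | C/C=C(\C)C(=O)c1c(O)cc(O)c([C@@H](CC(=O)OCC=C)c2ccccc2)c1O
F7 | step 5 | allyl (3S)-3-(3-{[(1R,3S)-2,2-dimethyl-3-(prop-1-en-2-yl)cyclobutyl]methyl}-2,4,6-trihydroxy-5-tigloylphenyl)-3-phenylpropanoate | C/C=C(\C)C(=O)c1c(O)c(C[C@H]2C[C@@H](C(C)=C)C2(C)C)c(O)c([C@@H](CC(=O)OCC=C)c3ccccc3)c1O
F8 | step 5 | open-chain tigloyl trione allyl ester, quaternary carbon configured as C6 of 13 | C=C(C)[C@@H]1C[C@H](C[C@@]2(CC=C(C)C)C(O)=C([C@@H](CC(=O)OCC=C)c3ccccc3)C(=O)C(C(=O)/C(C)=C/C)=C2O)C1(C)C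
F9 | step 5 | allyl ester of the (2R,3S)-cis epimer of 13 | C=C(C)[C@@H]1C[C@H](C[C@@]2(CC=C(C)C)C(=O)C([C@@H](CC(=O)OCC=C)c3ccccc3)=C3O[C@H](C)[C@H](C)C(=O)C3=C2O)C1(C)C
F10 | step 5 | allyl ester of 13 | C=C(C)[C@@H]1C[C@H](C[C@@]2(CC=C(C)C)C(=O)C([C@@H](CC(=O)OCC=C)c3ccccc3)=C3O[C@H](C)[C@@H](C)C(=O)C3=C2O)C1(C)C
F11 | step 4 | (2R,3S)-5,7-dihydroxy-2,3-dimethylchroman-4-one | C[C@H]1Oc2cc(O)cc(O)c2C(=O)[C@H]1C
F12 | step 4 | (2R,3R)-5,7-dihydroxy-2,3-dimethylchroman-4-one | C[C@H]1Oc2cc(O)cc(O)c2C(=O)[C@@H]1C
F13 | step 4 | (2R,3R,10S)-5-hydroxy-2,3-dimethyl-10-phenyl-2,3,9,10-tetrahydropyrano[2,3-f]chromene-4,8-dione | C[C@H]1Oc2c3[C@H](c4ccccc4)CC(=O)Oc3cc(O)c2C(=O)[C@@H]1C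
F14 | step 4 | prenyl (3S)-3-[(2R,3R)-5,7-dihydroxy-2,3-dimethyl-4-oxochroman-8-yl]-3-phenylpropanoate | C[C@H]1Oc2c([C@@H](CC(=O)OCC=C(C)C)c3ccccc3)c(O)cc(O)c2C(=O)[C@@H]1C
F15 | step 4 | prenyl (3S)-3-[(2R,3R)-5,7-dihydroxy-2,3-dimethyl-4-oxo-6-prenylchroman-8-yl]-3-phenylpropanoate | C[C@H]1Oc2c([C@@H](CC(=O)OCC=C(C)C)c3ccccc3)c(O)c(CC=C(C)C)c(O)c2C(=O)[C@@H]1C
F16 | step 2 | (4S)-4-phenyl-6-tigloylchromane-2,5,7-triol (lactol, anomer mixture) | OC1C[C@@H](c2ccccc2)c3c(O1)cc(O)c(C(=O)/C(C)=C/C)c3O
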